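The chromone is disconnected at O1–C8a and C4–C4a. The feature exploited is that C4a (acyl-bearing) and C8a (O1-bearing) are neighbouring carbons of ring A, set between the C5 oxygen and the C8 benzyl group, so a ring-A aryne spanning C4a–C8a can be inserted into the C–O bond of an α-methoxycinnamic acid. In one operation the carboxylate oxygen becomes O1 at C8a and the acyl group lands on C4a, giving the 2'-hydroxy-α-methoxychalcone. The aryne precursor is a pentasubstituted ortho-silylaryl triflate: SiMe3 at C4a, OTf at C8a, OBn at C5, OMe at C7 and the O-benzylated hydroxybenzyl group at C8.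

Key step: step 8

Remark: ring-A carbons are referred to by their flavone locants (C4a, C5, C6, C7, C8, C8a) from the first intermediate on. The Z descriptor of 14, 15 and 17 (methoxy cis to aryl) is the expected thermodynamic geometry; it is erased in step 9, so an E/Z mixture would serve equally.

Step 1
Reactants: 1 5-methoxyresorcinol
Product: 2 2,4-dihydroxy-6-methoxybenzaldehyde
Conditions: POCl3 (1.1 equiv), DMF (1.5 equiv), EtOAc, 0 °C to rt; then H2O, 50 °C
Reagents that add atoms: N,N-dimethylformamide CN(C)C=O (formyl carbon); water O (carbonyl oxygen)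
Why: Vilsmeier–Haack formylation of the phloroglucinol monoether should go para to one hydroxyl, i.e. at the carbon between OH and OMe, which is the future C8; the symmetric 2,6-dihydroxy isomer is the expected minor by-product and is removed by crystallisation.

Step 2
Reactants: 2 2,4-dihydroxy-6-methoxybenzaldehyde
Product: 3 4-(benzyloxy)-2-hydroxy-6-methoxybenzaldehyde
Conditions: BnBr (1.05 equiv), K2CO3 (1.1 equiv), acetone, 56 °C
Reagents that add atoms: benzyl bromide BrCc1ccccc1
Why: Williamson etherification is selective for the 4-hydroxyl (the future C5 oxygen), which is the more acidic one and is not tied up in the hydrogen bond to the formyl group that deactivates the 2-hydroxyl.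

Step 3
Reactants: 3 4-(benzyloxy)-2-hydroxy-6-methoxybenzaldehyde; 4 1-(benzyloxy)-2-bromobenzene
Product: 6 rac-[4-(benzyloxy)-2-hydroxy-6-methoxyphenyl][2-(benzyloxy)phenyl]methanol, via [2-(benzyloxy)phenyl]magnesium bromide 5 (not isolated)
Conditions: 4, Mg, THF, reflux; then 3 (0.4 equiv relative to 5), THF, 0 °C to rt; aq. NH4Cl
Reagents that add atoms: none
Why: Grignard addition to the aldehyde, the first equivalent being consumed by the phenol to give a magnesium phenoxide that chelates and activates the carbonyl; the carbinol centre is formed as a racemate and is removed in step 4.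

Step 4
Reactants: 6 rac-[4-(benzyloxy)-2-hydroxy-6-methoxyphenyl][2-(benzyloxy)phenyl]methanol
Product: 7 2-[2-(benzyloxy)benzyl]-5-(benzyloxy)-3-methoxyphenol
Conditions: Et3SiH (3 equiv), TFA (5 equiv), CH2Cl2, 0 °C
Reagents that add atoms: none
Why: Ionic hydrogenation, in which TFA ionises the doubly oxygen-stabilised benzhydrol to a quinone-methide-type cation that is trapped by hydride from the silane, while aryl benzyl ethers should survive the short, cold exposure to acid.

Step 5
Reactants: 7 2-[2-(benzyloxy)benzyl]-5-(benzyloxy)-3-methoxyphenol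
Product: 8 6-[2-(benzyloxy)benzyl]-3-(benzyloxy)-2-bromo-5-methoxyphenol
Conditions: NBS (1.0 equiv), i-Pr2NH (10 mol%), CH2Cl2, -78 to 0 °C, dark
Reagents that add atoms: N-bromosuccinimide O=C1CCC(=O)N1Br
Why: Amine-catalysed ortho-selective electrophilic bromination of a phenol (the N-bromoamine is delivered through hydrogen bonding to the OH) should place bromine at C4a, the only free ortho position, in preference to C6, which is screened by two ether groups.

Step 6
Reactants: 8 6-[2-(benzyloxy)benzyl]-3-(benzyloxy)-2-bromo-5-methoxyphenol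
Product: 11 6-[2-(benzyloxy)benzyl]-3-(benzyloxy)-5-methoxy-2-(trimethylsilyl)phenyl trifluoromethanesulfonate (SiMe3 at C4a, OTf at C8a), via aryl trimethylsilyl ether 9 (not isolated), via lithium 2-silylphenoxide 10 (not isolated)
Conditions: HMDS, THF, 65 °C, evaporate; n-BuLi (1.1 equiv), THF, -78 °C; Tf2O (1.2 equiv), -78 °C to rt
Reagents that add atoms: hexamethyldisilazane C[Si](C)(C)N[Si](C)(C)C; trifluoromethanesulfonic anhydride FC(F)(F)S(=O)(=O)OS(=O)(=O)C(F)(F)F
Why: O-silylation, bromine–lithium exchange and retro-Brook 1,3-O-to-C silyl migration give the ortho-silylphenoxide, which is trapped as the triflate; the exchange is far faster than deprotonation of the benzylic positions at -78 °C, and no acid that could protodesilylate the electron-rich ring is used from here on.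

Step 7
Reactants: 12 4-(benzyloxy)-3-methoxybenzaldehyde (O-benzylvanillin); 13 methyl methoxyacetate
Product: 15 (Z)-3-[4-(benzyloxy)-3-methoxyphenyl]-2-methoxyacrylic acid, via methyl (Z)-3-[4-(benzyloxy)-3-methoxyphenyl]-2-methoxyacrylate 14 (not isolated)
Conditions: 13 (3 equiv), NaOMe (3 equiv), MeOH/THF, 0 °C to reflux; then 2 M NaOH, 60 °C; then HCl to pH 2
Reagents that add atoms: sodium hydroxide [Na+].[OH-] (carboxyl OH oxygen)
Why: Claisen-type aldol condensation of the ester enolate with the non-enolisable aldehyde, followed by E1cB dehydration, gives the thermodynamically preferred Z enol ether ester (ester trans to aryl), which is saponified in the same pot.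

Step 8
Reactants: 11 6-[2-(benzyloxy)benzyl]-3-(benzyloxy)-5-methoxy-2-(trimethylsilyl)phenyl trifluoromethanesulfonate; 15 (Z)-3-[4-(benzyloxy)-3-methoxyphenyl]-2-methoxyacrylic acid
Product: 17 (Z)-1-{3-[2-(benzyloxy)benzyl]-6-(benzyloxy)-2-hydroxy-4-methoxyphenyl}-3-[4-(benzyloxy)-3-methoxyphenyl]-2-methoxyprop-2-en-1-one, via 3-[2-(benzyloxy)benzyl]-6-(benzyloxy)-4-methoxy-1,2-didehydrobenzene 16 (not isolated)
Conditions: CsF (4 equiv, dried), 15 (1.2 equiv), THF, 125 °C, sealed tube; pH 6 phosphate buffer work-up
Reagents that add atoms: none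
Why: Fluoride attacks silicon and triflate leaves to give aryne 16; the cesium carboxylate adds through oxygen at C8a, and the aryl anion thus formed at C4a attacks the adjacent ester carbonyl through a four-membered alkoxide that opens to the ortho-acylphenoxide, a net insertion of the aryne into the acid C–O bond. The closest known reaction is the fluoride-induced aryne insertion into carboxylic acids that gives ortho-hydroxyaryl ketones, α,β-unsaturated acids included. No ring is closed and no stereocentre is formed; the alkene geometry is carried through unchanged and is irrelevant later. The step needs one orientation of addition, which is secured by the C5 benzyloxy group: by induction and aryne distortion it makes C8a the electrophilic terminus and places the negative charge at C4a next to oxygen, an effect expected to outweigh the steric bias of the C8 benzyl group. It also needs acyl transfer to beat protonation of the aryl anion, which high temperature and the absence of other proton sources favour. Ring closure of the phenoxide onto the enone is slowed by the electron-donating α-methoxy group, and any flavanone formed would converge on 19 in step 9.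

Step 9
Reactants: 17 (Z)-1-{3-[2-(benzyloxy)benzyl]-6-(benzyloxy)-2-hydroxy-4-methoxyphenyl}-3-[4-(benzyloxy)-3-methoxyphenyl]-2-methoxyprop-2-en-1-one
Product: 19 5-(benzyloxy)-8-[2-(benzyloxy)benzyl]-2-[4-(benzyloxy)-3-methoxyphenyl]-3,7-dimethoxy-4H-chromen-4-one, via 3-methoxyflavanone 18 (not isolated)
Conditions: I2 (10 mol%), dry DMSO, 120 °C; aq. Na2S2O3
Reagents that add atoms: none
Why: Iodine–DMSO oxidative cyclisation of a 2'-hydroxychalcone, in which 6-endo oxa-Michael addition of the C8a hydroxyl gives flavanone 18, iodination at C3 and loss of HI then give the chromone, and DMSO re-oxidises the iodide so that iodine stays catalytic.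

Step 10
Reactants: 19 5-(benzyloxy)-8-[2-(benzyloxy)benzyl]-2-[4-(benzyloxy)-3-methoxyphenyl]-3,7-dimethoxy-4H-chromen-4-one
Product: 20 5-hydroxy-8-(2-hydroxybenzyl)-2-(4-hydroxy-3-methoxyphenyl)-3,7-dimethoxy-4H-chromen-4-one (target)
Conditions: H2 (1 atm), 10% Pd/C, EtOAc/MeOH, rt
Reagents that add atoms: none
Why: Catalytic hydrogenolysis cleaves the three aryl benzyl ethers, while the tetrasubstituted chromone C2=C3 bond, the methyl ethers and the diarylmethane should be inert at ambient pressure if the reaction is stopped once debenzylation is complete.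

Compound list
1 | 5-methoxyresorcinol | COc1cc(O)cc(O)c1 | starting material
2 | 2,4-dihydroxy-6-methoxybenzaldehyde | COc1cc(O)cc(O)c1C=O | intermediate
3 | 4-(benzyloxy)-2-hydroxy-6-methoxybenzaldehyde | COc1cc(OCc2ccccc2)cc(O)c1C=O | intermediate
4 | 1-(benzyloxy)-2-bromobenzene | Brc1ccccc1OCc1ccccc1 | starting material
5 | [2-(benzyloxy)phenyl]magnesium bromide | Br[Mg]c1ccccc1OCc1ccccc1 | intermediate
6 | rac-[4-(benzyloxy)-2-hydroxy-6-methoxyphenyl][2-(benzyloxy)phenyl]methanol | COc1cc(OCc2ccccc2)cc(O)c1C(O)c1ccccc1OCc1ccccc1 | intermediate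
7 | 2-[2-(benzyloxy)benzyl]-5-(benzyloxy)-3-methoxyphenol | COc1cc(OCc2ccccc2)cc(O)c1Cc1ccccc1OCc1ccccc1 | intermediate
8 | 6-[2-(benzyloxy)benzyl]-3-(benzyloxy)-2-bromo-5-methoxyphenol | COc1cc(OCc2ccccc2)c(Br)c(O)c1Cc1ccccc1OCc1ccccc1 | intermediate
9 | {6-[2-(benzyloxy)benzyl]-3-(benzyloxy)-2-bromo-5-methoxyphenoxy}trimethylsilane | COc1cc(OCc2ccccc2)c(Br)c(O[Si](C)(C)C)c1Cc1ccccc1OCc1ccccc1 | intermediate
10 | lithium 6-[2-(benzyloxy)benzyl]-3-(benzyloxy)-5-methoxy-2-(trimethylsilyl)phenolate | [Li+].[O-]c1c([Si](C)(C)C)c(OCc2ccccc2)cc(OC)c1Cc1ccccc1OCc1ccccc1 | intermediate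
11 | 6-[2-(benzyloxy)benzyl]-3-(benzyloxy)-5-methoxy-2-(trimethylsilyl)phenyl trifluoromethanesulfonate | C[Si](C)(C)c1c(OCc2ccccc2)cc(OC)c(Cc2ccccc2OCc2ccccc2)c1OS(=O)(=O)C(F)(F)F | intermediate
12 | 4-(benzyloxy)-3-methoxybenzaldehyde | COc1cc(C=O)ccc1OCc1ccccc1 | starting material
13 | methyl methoxyacetate | COCC(=O)OC | starting material
14 | methyl (Z)-3-[4-(benzyloxy)-3-methoxyphenyl]-2-methoxyacrylate | CO/C(C(=O)OC)=C\c1ccc(OCc2ccccc2)c(OC)c1 | intermediate
15 | (Z)-3-[4-(benzyloxy)-3-methoxyphenyl]-2-methoxyacrylic acid | CO/C(C(=O)O)=C\c1ccc(OCc2ccccc2)c(OC)c1 | intermediate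
16 | 3-[2-(benzyloxy)benzyl]-6-(benzyloxy)-4-methoxy-1,2-didehydrobenzene (aryne across C4a–C8a) | COC1=C(Cc2ccccc2OCc2ccccc2)C#CC(OCc2ccccc2)=C1 | intermediate
17 | (Z)-1-{3-[2-(benzyloxy)benzyl]-6-(benzyloxy)-2-hydroxy-4-methoxyphenyl}-3-[4-(benzyloxy)-3-methoxyphenyl]-2-methoxyprop-2-en-1-one | CO/C(=C\c1ccc(OCc2ccccc2)c(OC)c1)C(=O)c1c(O)c(Cc2ccccc2OCc2ccccc2)c(OC)cc1OCc1ccccc1 | intermediate
18 | 5-(benzyloxy)-8-[2-(benzyloxy)benzyl]-2-[4-(benzyloxy)-3-methoxyphenyl]-3,7-dimethoxychroman-4-one (racemic mixture of C2/C3 diastereomers) | COc1cc(C2Oc3c(Cc4ccccc4OCc4ccccc4)c(OC)cc(OCc4ccccc4)c3C(=O)C2OC)ccc1OCc1ccccc1 | intermediate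
19 | 5-(benzyloxy)-8-[2-(benzyloxy)benzyl]-2-[4-(benzyloxy)-3-methoxyphenyl]-3,7-dimethoxy-4H-chromen-4-one | COc1cc(-c2oc3c(Cc4ccccc4OCc4ccccc4)c(OC)cc(OCc4ccccc4)c3c(=O)c2OC)ccc1OCc1ccccc1 | intermediate
20 | 5-hydroxy-8-(2-hydroxybenzyl)-2-(4-hydroxy-3-methoxyphenyl)-3,7-dimethoxy-4H-chromen-4-one | COc1cc(-c2oc3c(Cc4ccccc4O)c(OC)cc(O)c3c(=O)c2OC)ccc1O | target

Total step count: 10. Longest linear sequence: 9 steps (steps 1–6, 8, 9, 10); step 7 is the convergent branch.

Steps most likely to fail

Step 8. The aryl anion may be protonated before it reaches the ester carbonyl, so that the reaction stops at the O-aryl ester, or the carboxylate may add with the reverse orientation under steric pressure from the C8 benzyl group. The fallback sets out from bromophenol 8 and acid 15 and avoids the aryne altogether. Esterification (EDC·HCl, DMAP, CH2Cl2, rt) should give 6-[2-(benzyloxy)benzyl]-3-(benzyloxy)-2-bromo-5-methoxyphenyl (Z)-3-[4-(benzyloxy)-3-methoxyphenyl]-2-methoxyacrylate F1. Bromine–lithium exchange (t-BuLi, 2.1 equiv, THF, -100 °C) then generates the C4a aryllithium next to the ester, which undergoes the anionic ortho-Fries 1,3-O-to-C acyl shift. After aq. NH4Cl the route is rejoined at chalcone 17, with the site of acylation fixed by the position of the bromine.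

Step 9. The enol ether may be hydrolysed by adventitious HI and water with loss of the C3 methoxy group, ring A may be iodinated at C6, or the reaction may stall at the flavanone. The fallback sets out from 17 and separates closure from oxidation. Base-mediated oxa-Michael cyclisation (NaOAc, EtOH, reflux) gives flavanone 18, now isolated, and quinone dehydrogenation (DDQ, 1,4-dioxane, reflux) gives the chromone, rejoining the route at 19. No compound outside the list is made.

Step 5. Bromination may occur para to the hydroxyl (at C6) or twice on the very electron-rich ring. The fallback sets out from aldehyde 3 and installs the halogen before the benzyl unit, on the deactivated, hydrogen-bonded salicylaldehyde, where halogenation ortho to the chelated hydroxyl is the established pattern for 2-hydroxy-4,6-dialkoxy carbonyl compounds. NBS (MeCN, 0 °C) should give 4-(benzyloxy)-3-bromo-2-hydroxy-6-methoxybenzaldehyde F2. Addition of Grignard reagent 5 (THF, 0 °C to rt) gives rac-[4-(benzyloxy)-3-bromo-2-hydroxy-6-methoxyphenyl][2-(benzyloxy)phenyl]methanol F3, and ionic hydrogenation (Et3SiH, TFA, CH2Cl2, 0 °C) rejoins the route at bromophenol 8.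

Further compounds
F1 | step 8 | 6-[2-(benzyloxy)benzyl]-3-(benzyloxy)-2-bromo-5-methoxyphenyl (Z)-3-[4-(benzyloxy)-3-methoxyphenyl]-2-methoxyacrylate | CO/C(C(=O)Oc1c(Br)c(OCc2ccccc2)cc(OC)c1Cc1ccccc1OCc1ccccc1)=C\c1ccc(OCc2ccccc2)c(OC)c1
F0 | step 9 | none | none
F2 | step 5 | 4-(benzyloxy)-3-bromo-2-hydroxy-6-methoxybenzaldehyde | COc1cc(OCc2ccccc2)c(Br)c(O)c1C=O
F3 | step 5 | rac-[4-(benzyloxy)-3-bromo-2-hydroxy-6-methoxyphenyl][2-(benzyloxy)phenyl]methanol | COc1cc(OCc2ccccc2)c(Br)c(O)c1C(O)c1ccccc1OCc1ccccc1
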